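**Retrosynthetic overview** (germacrane numbering C1–C15 is used for all intermediates)

1. Feature: a 3(2H)-furanone ring (O–C10–C1(=O)–C2=C3) bridges a ten-membered carbocycle (C1–C10). Its C2=C3–C4=C5 diene is E at C2=C3 (inside the furanone) and Z at C4=C5, the cis,trans pattern left by conrotatory opening of a cis-fused cyclobutene.
2. Key disconnection: cut C2–C3 and C4–C5 and rejoin C2–C5. This leads back to the lactone-fused (Z)-cyclooctenone 29 with a C10 alkynyl ether (C3≡C4–C15); its intramolecular [2+2] addition and 4π opening close the furanone and the ten-membered ring in one operation.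
3. Cyclooctenone: C1–C2 bond by intramolecular Nozaki–Hiyama–Kishi reaction of a Z vinyl iodide with the C1 aldehyde, then oxidation. Olefin metathesis is avoided here because the ynol ether would take part.
4. C7–C8 bond: CrCl2 allylation of aldehyde 15 (fragment A, from (S)-citramalic acid; the ynol ether is made early because its formation needs n-BuLi) with bromomethyl butenolide 22 (fragment B). A Mitsunobu inversion then installs the (R)-2-methylbutanoate. C15 is carried as a 4-methoxybenzyl ether because fluoride is needed twice on the way.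
5. Ring order: butenolide (ring-closing metathesis; it becomes the methylene lactone) → cyclooctenone → furanone and ten-membered ring together; the last step frees C15–OH.

Key step: step 21

Remark on the chemistry (assumption): allylchromium additions are taken to pass through the closed chair transition state, so the ring-locked allyl unit of 22 should give the 7,8-anti (8S) alcohol in step 15; step 16 is built on this outcome.

**Fragment A (steps 1–10)**

Step 1
Reactants: 1 (S)-citramalic acid
Product: 2 2-[(4S)-2,2,4-trimethyl-5-oxo-1,3-dioxolan-4-yl]acetic acid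
Conditions: 2,2-dimethoxypropane, TsOH (cat.), rt
Reagents that add atoms: 2,2-dimethoxypropane, COC(C)(C)OC
Why: Acid-catalysed acetal exchange (dioxolanone formation) should engage only the α-hydroxy acid unit in the five-membered ring, as in the malic acid series, which differentiates the two carboxyl groups without touching the C10 stereocentre taken from the chiral pool.

Step 2
Reactants: 2 2-[(4S)-2,2,4-trimethyl-5-oxo-1,3-dioxolan-4-yl]acetic acid
Product: 3 (5S)-5-(2-hydroxyethyl)-2,2,5-trimethyl-1,3-dioxolan-4-one
Conditions: BH3·SMe2, THF, 0 °C to rt; MeOH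
Reagents that add atoms: none
Why: Borane reduction is chemoselective for the free carboxylic acid over the ester-type dioxolanone carbonyl, so the C8 primary alcohol should form.

Step 3
Reactants: 3 (5S)-5-(2-hydroxyethyl)-2,2,5-trimethyl-1,3-dioxolan-4-one
Product: 4 (5S)-5-[2-(tert-butyldimethylsilyloxy)ethyl]-2,2,5-trimethyl-1,3-dioxolan-4-one
Conditions: TBSCl, imidazole, CH2Cl2, 0 °C
Reagents that add atoms: tert-butyldimethylsilyl chloride, CC(C)(C)[Si](C)(C)Cl
Why: Imidazole-promoted silylation of the primary alcohol is routine and blocks acid-induced translactonisation of the hydroxyethyl dioxolanone.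

Step 4
Reactants: 4 (5S)-5-[2-(tert-butyldimethylsilyloxy)ethyl]-2,2,5-trimethyl-1,3-dioxolan-4-one
Product: 5 (2S)-4-(tert-butyldimethylsilyloxy)-2-methylbutane-1,2-diol
Conditions: LiAlH4, THF, 0 °C
Reagents that add atoms: none
Why: Hydride reduction of the dioxolanone (an activated ester) with LiAlH4 should release the C1 primary alcohol and the tertiary C10 hydroxyl, the acetonide carbon leaving as propan-2-ol and the TBS ether surviving.

Step 5
Reactants: 5 (2S)-4-(tert-butyldimethylsilyloxy)-2-methylbutane-1,2-diol
Product: 6 (2S)-4-(tert-butyldimethylsilyloxy)-2-methyl-1-(triisopropylsilyloxy)butan-2-ol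
Conditions: TIPSCl, imidazole, DMF, rt
Reagents that add atoms: triisopropylsilyl chloride, CC(C)[Si](Cl)(C(C)C)C(C)C
Why: Silylation with a bulky chlorosilane is selective for the primary over the tertiary hydroxyl, and TIPS is chosen because it cannot migrate to the neighbouring tertiary oxygen and outlasts TBS toward fluoride.

Step 6
Reactants: 6 (2S)-4-(tert-butyldimethylsilyloxy)-2-methyl-1-(triisopropylsilyloxy)butan-2-ol; 7 trichloroethylene
Product: 9 (2S)-4-(tert-butyldimethylsilyloxy)-2-[(E)-1,2-dichloroethenyloxy]-2-methyl-1-(triisopropylsilyloxy)butane, via dichloroacetylene 8 (not isolated)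
Conditions: KH, THF, 0 °C; then Cl2C=CHCl, −40 °C to rt
Reagents that add atoms: none
Why: O-vinylation by the dichlorovinyl ether route: KH converts trichloroethylene into dichloroacetylene, to which the tertiary potassium alkoxide adds in anti fashion to give the (E)-1,2-dichlorovinyl ether, a migration of the bulky silyl groups to the tertiary oxygen being contra-thermodynamic.

Step 7
Reactants: 9 (2S)-4-(tert-butyldimethylsilyloxy)-2-[(E)-1,2-dichloroethenyloxy]-2-methyl-1-(triisopropylsilyloxy)butane
Product: 12 3-{[(2S)-4-(tert-butyldimethylsilyloxy)-2-methyl-1-(triisopropylsilyloxy)butan-2-yl]oxy}prop-2-yn-1-ol, via chloroalkynyl ether 10 (not isolated), via lithium alkynyl ether 11 (not isolated)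
Conditions: n-BuLi (2.3 equiv), THF, −78 to −40 °C; (CH2O)n, −78 °C to rt
Reagents that add atoms: paraformaldehyde (formaldehyde), C=O
Why: Dehydrochlorination and chlorine–lithium exchange with n-BuLi (the standard entry to lithium alkoxyacetylides) followed by hydroxymethylation with formaldehyde should install C15, all before any carbonyl group that n-BuLi would attack is present.

Step 8
Reactants: 12 3-{[(2S)-4-(tert-butyldimethylsilyloxy)-2-methyl-1-(triisopropylsilyloxy)butan-2-yl]oxy}prop-2-yn-1-ol
Product: 13 4-methoxybenzyl ether of 12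
Conditions: NaH, PMBCl, Bu4NI (cat.), THF/DMF, 0 °C to rt
Reagents that add atoms: 4-methoxybenzyl chloride, COc1ccc(CCl)cc1
Why: Williamson ether synthesis under basic conditions, which the ynol ether tolerates, masks C15–OH as a 4-methoxybenzyl ether that is inert to the fluoride used twice later.

Step 9
Reactants: 13 4-methoxybenzyl ether of 12
Product: 14 (3S)-3-{[3-(4-methoxybenzyloxy)prop-1-yn-1-yl]oxy}-3-methyl-4-(triisopropylsilyloxy)butan-1-ol
Conditions: Bu4NF (1.1 equiv), THF, 0 °C
Reagents that add atoms: none
Why: Fluoride-mediated desilylation should discriminate the unhindered primary TBS ether from the neopentyl-type TIPS ether, and the basic medium spares the acid-labile ynol ether.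

Step 10
Reactants: 14 (3S)-3-{[3-(4-methoxybenzyloxy)prop-1-yn-1-yl]oxy}-3-methyl-4-(triisopropylsilyloxy)butan-1-ol
Product: 15 (3S)-3-{[3-(4-methoxybenzyloxy)prop-1-yn-1-yl]oxy}-3-methyl-4-(triisopropylsilyloxy)butanal (fragment A)
Conditions: Dess–Martin periodinane, NaHCO3, CH2Cl2, 0 °C
Reagents that add atoms: none
Why: Buffered Dess–Martin oxidation gives the aldehyde under near-neutral conditions that avoid both acid hydration of the ynol ether and E1cB loss of the β-alkynyloxy group, the aldehyde being used without storage.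

**Fragment B (steps 11–14)**

Step 11
Reactants: 16 ethyl (Z)-3-iodoacrylate
Product: 18 (1Z)-1-iodopenta-1,4-dien-3-ol (racemic), via (Z)-3-iodoprop-2-enal 17 (not isolated)
Conditions: i-Bu2AlH, CH2Cl2, −78 °C; then CH2=CHMgBr, −78 to −20 °C
Reagents that add atoms: vinylmagnesium bromide, C=C[Mg]Br
Why: Partial reduction of the ester with i-Bu2AlH to the aldehyde oxidation level and in situ 1,2-addition of the vinyl Grignard reagent give the bis-allylic alcohol with the Z iodoalkene intact, the isomerisation-prone aldehyde never being isolated.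

Step 12
Reactants: 18 (1Z)-1-iodopenta-1,4-dien-3-ol (racemic)
Product: 19 (3S,1Z)-1-iodopenta-1,4-dien-3-ol
Conditions: Ti(OiPr)4 (0.2 equiv), L-(+)-diisopropyl tartrate (0.24 equiv), t-BuOOH (0.6 equiv), 4 Å MS, CH2Cl2, −20 °C
Reagents that add atoms: none
Why: Sharpless kinetic resolution: with the L-(+)-tartrate the (R)-enantiomer should be epoxidised at its vinyl group much faster (the electron-poor Z iodoalkene is inert), so that the (S)-alcohol, which carries the future C6 stereocentre, is recovered.

Step 13
Reactants: 19 (3S,1Z)-1-iodopenta-1,4-dien-3-ol; 20 2-(bromomethyl)acrylic acid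
Product: 21 (3S,1Z)-1-iodopenta-1,4-dien-3-yl 2-(bromomethyl)acrylate
Conditions: DCC, DMAP (5 mol %), CH2Cl2, −10 °C
Reagents that add atoms: none
Why: Steglich esterification acylates the oxygen with retention at C6, a low DMAP loading and temperature limiting attack on the allylic bromide.

Step 14
Reactants: 21 (3S,1Z)-1-iodopenta-1,4-dien-3-yl 2-(bromomethyl)acrylate
Product: 22 (5S)-3-(bromomethyl)-5-[(Z)-2-iodoethenyl]furan-2(5H)-one (fragment B)
Conditions: second-generation Grubbs catalyst (5 mol %), CH2Cl2, 40 °C
Reagents that add atoms: none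
Why: Ring-closing metathesis between the acrylate and the vinyl group should close the butenolide with loss of ethene, the Z vinyl iodide and the allylic bromide being spectators and the C6 stereocentre not being involved.

**Union and end game (steps 15–22)**

Step 15
Reactants: 15 (3S)-3-{[3-(4-methoxybenzyloxy)prop-1-yn-1-yl]oxy}-3-methyl-4-(triisopropylsilyloxy)butanal; 22 (5S)-3-(bromomethyl)-5-[(Z)-2-iodoethenyl]furan-2(5H)-one
Product: 23 (4R,5S)-4-[(1S,3S)-1-hydroxy-3-{[3-(4-methoxybenzyloxy)prop-1-yn-1-yl]oxy}-3-methyl-4-(triisopropylsilyloxy)butyl]-5-[(Z)-2-iodoethenyl]-3-methylideneoxolan-2-one (6S,7R,8S,10S)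
Conditions: CrCl2 (3 equiv), THF, 0 °C to rt
Reagents that add atoms: none
Why: Nozaki–Hiyama allylation: the allylchromium species from 22 should add through C7 in a closed chair (Zimmerman–Traxler) transition state, the aldehyde approaching the butenolide face anti to the C6 iodovinyl group (C6/C7 trans lactone) and the ring-locked E geometry of the allyl unit giving the 7,8-anti, that is (8S), alcohol, while the anhydrous, weakly Lewis acidic medium spares the ynol ether.

Step 16
Reactants: 23 the (8S) alcohol of step 15; 24 (R)-2-methylbutanoic acid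
Product: 25 (1R,3S)-1-{(2S,3R)-2-[(Z)-2-iodoethenyl]-4-methylidene-5-oxooxolan-3-yl}-3-{[3-(4-methoxybenzyloxy)prop-1-yn-1-yl]oxy}-3-methyl-4-(triisopropylsilyloxy)butyl (2R)-2-methylbutanoate (6S,7R,8R,10S)
Conditions: PPh3, diisopropyl azodicarboxylate, toluene, 0 °C to rt
Reagents that add atoms: none
Why: Mitsunobu esterification should install the (R)-2-methylbutanoate with SN2 inversion at C8, turning the (8S) alcohol into the (8R) ester of the target, the PPh3–azodicarboxylate adduct being formed first so that the phosphine does not add to the methylene lactone.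

Step 17
Reactants: 25 the (8R) ester of step 16
Product: 26 (1R,3S)-4-hydroxy-1-{(2S,3R)-2-[(Z)-2-iodoethenyl]-4-methylidene-5-oxooxolan-3-yl}-3-{[3-(4-methoxybenzyloxy)prop-1-yn-1-yl]oxy}-3-methylbutyl (2R)-2-methylbutanoate
Conditions: Bu4NF, AcOH (1:1), THF, rt
Reagents that add atoms: none
Why: Buffered fluoride desilylation removes the TIPS group without generating a free alkoxide that could trigger acyl migration, and without acid that would hydrate the ynol ether.

Step 18
Reactants: 26 the C1 primary alcohol of step 17
Product: 27 (1R,3S)-1-{(2S,3R)-2-[(Z)-2-iodoethenyl]-4-methylidene-5-oxooxolan-3-yl}-3-{[3-(4-methoxybenzyloxy)prop-1-yn-1-yl]oxy}-3-methyl-4-oxobutyl (2R)-2-methylbutanoate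
Conditions: Dess–Martin periodinane, NaHCO3, CH2Cl2, 0 °C
Reagents that add atoms: none
Why: Buffered Dess–Martin oxidation converts the neopentyl-type primary alcohol into the non-enolisable C1 aldehyde without touching the vinyl iodide, the methylene lactone or the ynol ether.

Step 19
Reactants: 27 the C1 aldehyde of step 18
Product: 28 (6R,7R,8R,10S)-configured (2Z)-cyclooct-2-en-1-ol fused at C6–C7 to the α-methylene-γ-lactone, with the C10 methyl group, the C10 3-(4-methoxybenzyloxy)prop-1-yn-1-yl ether and the C8 (2R)-2-methylbutanoate (mixture of C1 epimers)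
Conditions: CrCl2 (8 equiv), NiCl2 (cat.), DMSO, rt, 2 mM
Reagents that add atoms: none
Why: Intramolecular Nozaki–Hiyama–Kishi reaction: zerovalent nickel inserts into the Z vinyl iodide, transmetallation to trivalent chromium gives a vinylchromium species that adds to the C1 aldehyde with retention of alkene geometry, and the trans lactone holds the two chains close enough for eight-membered ring closure at high dilution, the new C1 carbinol centre being irrelevant because it is oxidised next.

Step 20
Reactants: 28 the cyclooctenol of step 19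
Product: 29 (6R,7R,8R,10S)-configured lactone-fused (2Z)-cyclooct-2-en-1-one with the C10 3-(4-methoxybenzyloxy)prop-1-yn-1-yl ether and the C8 (2R)-2-methylbutanoate (key-step precursor)
Conditions: Dess–Martin periodinane, NaHCO3, CH2Cl2, 0 °C to rt
Reagents that add atoms: none
Why: Dess–Martin oxidation of the allylic alcohol should give the Z cyclooctenone, both C1 epimers converging on one ketone.

Step 21
Reactants: 29 the alkynyl ether of the lactone-fused cyclooctenone
Product: 31 15-O-(4-methoxybenzyl) ether of the target (6R,7R,8R,10S; 2E,4Z), via cis-fused cyclobutene 30 (not isolated)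
Conditions: AgNTf2 (10 mol %), 4 Å MS, CH2Cl2, −20 °C to rt
Reagents that add atoms: none
Why: Proposed new method: monovalent silver from AgNTf2 is expected to activate the enone of 29 so that the electron-rich ynol ether carbon C4 adds to the enone β-carbon C5, and the resulting enolate carbon C2 then collapses onto the alkoxyketenium carbon C3 to give the cis-fused cyclobutene 30, whose donor–acceptor substituted C2–C5 bond should open in a thermal conrotatory 4π electrocyclic step to the diene 31. The closest known reaction types are the AgNTf2-catalysed [2+2] cycloaddition of siloxyalkynes with enones, the Ficini ynamine–enone cycloaddition, and the thermal opening of ring-fused cyclobutenes used as a two-carbon ring expansion (the same net change as a PtCl2-catalysed enyne skeletal rearrangement of a cycloalkene-tethered alkyne). The furanone ring closes by 5-exo-dig attack of C2 on C3 through the O–C10–C1 tether, and the ten-membered carbocycle arises by cleavage of the shared C2–C5 bond of the bicyclo[6.2.0] unit, that is by ring expansion and not by a separate cyclisation. No stereocentre is created in 31: the transient centres C2 and C5 are set cis by the three-atom tether, and C6, C7, C8 and C10 are untouched. The step needs C4-to-C5 and C3-to-C2 regiochemistry, secured by polarity matching and by the fact that attack of C4 on the C1 carbonyl would place a linear ketenium inside a five-membered ring; it also needs the 2E,4Z diene, secured because the new five-membered ring forces C1 to rotate outward so that conrotation turns C6 inward. The tertiary ynol ether is kept at or below room temperature to avoid retro-ene loss of a ketene, and molecular sieves exclude the water that would hydrate it.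

Step 22
Reactants: 31 15-O-(4-methoxybenzyl) ether of the target
Product: 32 target CNP0307052.2
Conditions: DDQ, CH2Cl2/pH 7 buffer, 0 °C
Reagents that add atoms: none
Why: Oxidative cleavage of the 4-methoxybenzyl ether with DDQ (benzylic hydride abstraction then hydrolysis) should free C15–OH under neutral conditions that leave the methylene lactone, the ester and the electron-poor furanone diene untouched.

**Compound list**

1 | (S)-citramalic acid | OC(=O)[C@](C)(CC(=O)O)O | starting material
2 | 2-[(4S)-2,2,4-trimethyl-5-oxo-1,3-dioxolan-4-yl]acetic acid | O=C1OC(C)(C)O[C@@]1(C)CC(=O)O | intermediate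
3 | (5S)-5-(2-hydroxyethyl)-2,2,5-trimethyl-1,3-dioxolan-4-one | O=C1OC(C)(C)O[C@@]1(C)CCO | intermediate
4 | (5S)-5-[2-(tert-butyldimethylsilyloxy)ethyl]-2,2,5-trimethyl-1,3-dioxolan-4-one | O=C1OC(C)(C)O[C@@]1(C)CCO[Si](C)(C)C(C)(C)C | intermediate
5 | (2S)-4-(tert-butyldimethylsilyloxy)-2-methylbutane-1,2-diol | OC[C@@](C)(O)CCO[Si](C)(C)C(C)(C)C | intermediate
6 | (2S)-4-(tert-butyldimethylsilyloxy)-2-methyl-1-(triisopropylsilyloxy)butan-2-ol | CC(C)[Si](OC[C@@](C)(O)CCO[Si](C)(C)C(C)(C)C)(C(C)C)C(C)C | intermediate
7 | trichloroethylene | ClC=C(Cl)Cl | starting material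
8 | dichloroacetylene | ClC#CCl | intermediate (not isolated)
9 | (2S)-4-(tert-butyldimethylsilyloxy)-2-[(E)-1,2-dichloroethenyloxy]-2-methyl-1-(triisopropylsilyloxy)butane | Cl/C=C(/Cl)O[C@](C)(CO[Si](C(C)C)(C(C)C)C(C)C)CCO[Si](C)(C)C(C)(C)C | intermediate
10 | (2S)-4-(tert-butyldimethylsilyloxy)-2-(chloroethynyloxy)-2-methyl-1-(triisopropylsilyloxy)butane | ClC#CO[C@](C)(CO[Si](C(C)C)(C(C)C)C(C)C)CCO[Si](C)(C)C(C)(C)C | intermediate (not isolated)
11 | lithium 2-{[(2S)-4-(tert-butyldimethylsilyloxy)-2-methyl-1-(triisopropylsilyloxy)butan-2-yl]oxy}ethynide | [Li]C#CO[C@](C)(CO[Si](C(C)C)(C(C)C)C(C)C)CCO[Si](C)(C)C(C)(C)C | intermediate (not isolated)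
12 | 3-{[(2S)-4-(tert-butyldimethylsilyloxy)-2-methyl-1-(triisopropylsilyloxy)butan-2-yl]oxy}prop-2-yn-1-ol | OCC#CO[C@](C)(CO[Si](C(C)C)(C(C)C)C(C)C)CCO[Si](C)(C)C(C)(C)C | intermediate
13 | 4-methoxybenzyl ether of 12 | COc1ccc(COCC#CO[C@](C)(CO[Si](C(C)C)(C(C)C)C(C)C)CCO[Si](C)(C)C(C)(C)C)cc1 | intermediate
14 | (3S)-3-{[3-(4-methoxybenzyloxy)prop-1-yn-1-yl]oxy}-3-methyl-4-(triisopropylsilyloxy)butan-1-ol | COc1ccc(COCC#CO[C@](C)(CO[Si](C(C)C)(C(C)C)C(C)C)CCO)cc1 | intermediate
15 | (3S)-3-{[3-(4-methoxybenzyloxy)prop-1-yn-1-yl]oxy}-3-methyl-4-(triisopropylsilyloxy)butanal | COc1ccc(COCC#CO[C@](C)(CO[Si](C(C)C)(C(C)C)C(C)C)CC=O)cc1 | intermediate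
16 | ethyl (Z)-3-iodoacrylate | CCOC(=O)/C=C\I | starting material
17 | (Z)-3-iodoprop-2-enal | O=C/C=C\I | intermediate (not isolated)
18 | (1Z)-1-iodopenta-1,4-dien-3-ol, racemic | OC(C=C)/C=C\I | intermediate
19 | (3S,1Z)-1-iodopenta-1,4-dien-3-ol | O[C@@H](C=C)/C=C\I | intermediate
20 | 2-(bromomethyl)acrylic acid | C=C(CBr)C(=O)O | starting material
21 | (3S,1Z)-1-iodopenta-1,4-dien-3-yl 2-(bromomethyl)acrylate | C=C(CBr)C(=O)O[C@@H](C=C)/C=C\I | intermediate
22 | (5S)-3-(bromomethyl)-5-[(Z)-2-iodoethenyl]furan-2(5H)-one | O=C1O[C@H](/C=C\I)C=C1CBr | intermediate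
23 | (4R,5S)-4-[(1S,3S)-1-hydroxy-3-{[3-(4-methoxybenzyloxy)prop-1-yn-1-yl]oxy}-3-methyl-4-(triisopropylsilyloxy)butyl]-5-[(Z)-2-iodoethenyl]-3-methylideneoxolan-2-one | C=C1C(=O)O[C@H](/C=C\I)[C@H]1[C@@H](O)C[C@@](C)(CO[Si](C(C)C)(C(C)C)C(C)C)OC#CCOCc1ccc(OC)cc1 | intermediate
24 | (R)-2-methylbutanoic acid | OC(=O)[C@H](C)CC | starting material
25 | (1R,3S)-1-{(2S,3R)-2-[(Z)-2-iodoethenyl]-4-methylidene-5-oxooxolan-3-yl}-3-{[3-(4-methoxybenzyloxy)prop-1-yn-1-yl]oxy}-3-methyl-4-(triisopropylsilyloxy)butyl (2R)-2-methylbutanoate | C=C1C(=O)O[C@H](/C=C\I)[C@H]1[C@H](OC(=O)[C@H](C)CC)C[C@@](C)(CO[Si](C(C)C)(C(C)C)C(C)C)OC#CCOCc1ccc(OC)cc1 | intermediate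
26 | (1R,3S)-4-hydroxy-1-{(2S,3R)-2-[(Z)-2-iodoethenyl]-4-methylidene-5-oxooxolan-3-yl}-3-{[3-(4-methoxybenzyloxy)prop-1-yn-1-yl]oxy}-3-methylbutyl (2R)-2-methylbutanoate | C=C1C(=O)O[C@H](/C=C\I)[C@H]1[C@H](OC(=O)[C@H](C)CC)C[C@@](C)(CO)OC#CCOCc1ccc(OC)cc1 | intermediate
27 | (1R,3S)-1-{(2S,3R)-2-[(Z)-2-iodoethenyl]-4-methylidene-5-oxooxolan-3-yl}-3-{[3-(4-methoxybenzyloxy)prop-1-yn-1-yl]oxy}-3-methyl-4-oxobutyl (2R)-2-methylbutanoate | C=C1C(=O)O[C@H](/C=C\I)[C@H]1[C@H](OC(=O)[C@H](C)CC)C[C@@](C)(C=O)OC#CCOCc1ccc(OC)cc1 | intermediate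
28 | (6R,7R,8R,10S)-lactone-fused (2Z)-cyclooct-2-en-1-ol with C10 3-(4-methoxybenzyloxy)prop-1-yn-1-yl ether and C8 (2R)-2-methylbutanoate, C1 epimers | C=C1C(=O)O[C@@H]2/C=C\C(O)[C@](C)(C[C@@H](OC(=O)[C@H](C)CC)[C@@H]12)OC#CCOCc1ccc(OC)cc1 | intermediate
29 | (6R,7R,8R,10S)-lactone-fused (2Z)-cyclooct-2-en-1-one with C10 3-(4-methoxybenzyloxy)prop-1-yn-1-yl ether and C8 (2R)-2-methylbutanoate (key-step precursor) | C=C1C(=O)O[C@@H]2/C=C\C(=O)[C@](C)(C[C@@H](OC(=O)[C@H](C)CC)[C@@H]12)OC#CCOCc1ccc(OC)cc1 | intermediate
30 | cis-fused cyclobutene: C2–C3 and C4–C5 bonded, C3=C4 double bond, H2 and H5 cis, other centres as in 29 | C=C1C(=O)O[C@@H]2[C@H]3C(COCc5ccc(OC)cc5)=C4O[C@@](C)(C[C@@H](OC(=O)[C@H](C)CC)[C@@H]12)C(=O)[C@@H]34 | intermediate (not isolated)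
31 | 15-O-(4-methoxybenzyl) ether of the target (key-step product) | C=C1C(=O)O[C@@H]2/C=C(/COCc4ccc(OC)cc4)C3=CC(=O)[C@](C)(C[C@@H](OC(=O)[C@H](C)CC)[C@@H]12)O3 | intermediate
32 | CNP0307052.2 | C=C1C(=O)O[C@@H]2/C=C(/CO)C3=CC(=O)[C@](C)(C[C@@H](OC(=O)[C@H](C)CC)[C@@H]12)O3 | target

**Step count**

Total: 22 steps. Longest linear sequence: 18 steps (steps 1–10, then 15–22).

**Steps most likely to fail**

Step 21 (key step). The silver salt may bind the ynol ether and lead to hydration or oligomerisation instead of C4–C5 bond formation, or the tertiary ynol ether may fragment by retro-ene loss before it adds. The fallback uses known chemistry and leaves ground-state polar activation altogether: starting from 29, irradiation at 366 nm in CH2Cl2 at 0 °C should bring about the intramolecular enone–alkyne [2+2] photocycloaddition (three-atom tether, first bond C2–C3 in a five-membered ring), and the cyclobutene 30 would be isolated. Heating 30 in toluene at 60–80 °C should then open it in the thermal conrotatory sense, and the route is rejoined at 31. No new compound is made.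

Step 16. Formation of the alkoxyphosphonium ion at the hindered C8 carbinol may be slow, so that elimination toward C7 or participation of the lactone carbonyl (retention) competes with inversion. The fallback separates activation from displacement: starting from 23, chloromethanesulfonyl chloride and pyridine at 0 °C should give the C8 chloromethanesulfonate F1. F1 would then be displaced with caesium (R)-2-methylbutanoate and 18-crown-6 in toluene at 40 °C by an SN2 reaction, and the route is rejoined at 25.

Step 6. A silyl group may migrate to the tertiary alkoxide, or the hindered alkoxide may add too slowly to dichloroacetylene, so that an ether of a primary oxygen or unchanged alcohol results. The fallback avoids the alkoxide: starting from 6, acetic formic anhydride and pyridine should give the tertiary formate F2. CBr4 and PPh3 in CH2Cl2 should then dibromomethylenate the formyl group (Corey–Fuchs-type reagent) to the 2,2-dibromovinyl ether F3. n-BuLi (2.2 equiv) at −78 °C should convert F3 by bromine–lithium exchange, 1,2-shift and deprotonation into the lithium alkynyl ether 11, which is quenched with paraformaldehyde as in step 7, and the route is rejoined at 12.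

**Further compounds**

F0 | step 21 | none | none
F1 | step 16 | (8S)-chloromethanesulfonate of 23 | C=C1C(=O)O[C@H](/C=C\I)[C@H]1[C@@H](OS(=O)(=O)CCl)C[C@@](C)(CO[Si](C(C)C)(C(C)C)C(C)C)OC#CCOCc1ccc(OC)cc1
F2 | step 6 | (2S)-4-(tert-butyldimethylsilyloxy)-2-methyl-1-(triisopropylsilyloxy)butan-2-yl formate | O=CO[C@](C)(CO[Si](C(C)C)(C(C)C)C(C)C)CCO[Si](C)(C)C(C)(C)C
F3 | step 6 | (2S)-4-(tert-butyldimethylsilyloxy)-2-(2,2-dibromoethenyloxy)-2-methyl-1-(triisopropylsilyloxy)butane | BrC(Br)=CO[C@](C)(CO[Si](C(C)C)(C(C)C)C(C)C)CCO[Si](C)(C)C(C)(C)C
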